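The route opens both pyrone rings at the O1–C6 bond. Each arm of the target is a 6-ethyl-4-hydroxy-2-pyrone whose ring oxygen O1, C6 and the C6 ethyl group can be read as an ester oxygen that has added to the ethyl-bearing carbon of a but-1-ynyl ketone. One gold-catalysed operation therefore closes both heteroaromatic rings from a tri-O-benzyl (R)-acylphloroglucinol (ring A) carrying two CH2-linked tert-butyl 3-oxohept-4-ynoate arms, with isobutene as the only by-product. The arms come from alkylation of a ring A bis(benzylic bromide); the C5 methyl groups and the free phenols follow in three steps.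

Key step: step 8

Remark: the only stereocentre of the target is (R) and comes unchanged from (R)-2-methylbutanoic acid; salts that are merely reprotonated on work-up (phenoxides, zinc pyronates, the lithium enolate of a product keto ester) are not numbered separately.

**Route**

Step 1
Reactants: 1 phloroglucinol
Product: 3 2,4,6-trihydroxybenzene-1,3-dicarbaldehyde, via bis(iminium) dichloride 2 (not isolated)
Conditions: POCl3, DMF, dioxane, 0 °C → rt; then H2O
Reagents that add atoms: N,N-dimethylformamide, CN(C)C=O (both formyl carbons); water, O (both formyl oxygens)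
Why: Vilsmeier–Haack formylation, in which the chloroiminium ion attacks the triply activated ring twice and then stops because two iminium groups deactivate the last free carbon, and aqueous hydrolysis of the bis(iminium) salt releases both aldehydes.

Step 2
Reactants: 3 2,4,6-trihydroxybenzene-1,3-dicarbaldehyde; 4 (R)-2-methylbutanoic acid
Product: 6 (R)-2,4,6-trihydroxy-5-(2-methylbutanoyl)benzene-1,3-dicarbaldehyde, via (R)-2-methylbutanoyl chloride 5 (not isolated)
Conditions: 4, (COCl)2, cat. DMF, CH2Cl2, 0 °C → rt; then 3, TiCl4, CH2Cl2/MeNO2, 0 °C → rt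
Reagents that add atoms: none
Why: Friedel–Crafts acylation, in which TiCl4 activates the acid chloride and the only free ring carbon, ortho or para to all three oxygens, is acylated; the acid chloride is made without base so no ketene can form, and the (R)-centre of 4 should pass into 6 unchanged at this temperature (enantiomeric purity to be checked by chiral HPLC on 7).

Step 3
Reactants: 6 (R)-2,4,6-trihydroxy-5-(2-methylbutanoyl)benzene-1,3-dicarbaldehyde
Product: 7 (R)-2,4,6-tris(benzyloxy)-5-(2-methylbutanoyl)benzene-1,3-dicarbaldehyde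
Conditions: BnBr, K2CO3, DMF, 45 °C
Reagents that add atoms: benzyl bromide, BrCc1ccccc1
Why: Williamson ether synthesis, in which the three phenols, each acidified by two flanking carbonyl groups, are ionised by carbonate and benzylated on oxygen because every ring carbon is substituted and acceptor-bearing, while carbonate is too weak to deprotonate the ketone alpha-carbon and so should leave the (R)-centre alone.

Step 4
Reactants: 7 (R)-2,4,6-tris(benzyloxy)-5-(2-methylbutanoyl)benzene-1,3-dicarbaldehyde
Product: 8 (2R)-1-[2,4,6-tris(benzyloxy)-3,5-bis(hydroxymethyl)phenyl]-2-methylbutan-1-one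
Conditions: NaBH4, THF/MeOH, 0 °C
Reagents that add atoms: none
Why: Chemoselective borohydride reduction, in which both aldehydes react within minutes at 0 °C whereas the ketone, twisted out of plane between two ortho benzyloxy groups and bearing a branched alkyl group, is shielded from hydride.

Step 5
Reactants: 8 (2R)-1-[2,4,6-tris(benzyloxy)-3,5-bis(hydroxymethyl)phenyl]-2-methylbutan-1-one
Product: 9 (2R)-1-[2,4,6-tris(benzyloxy)-3,5-bis(bromomethyl)phenyl]-2-methylbutan-1-one
Conditions: PBr3, CH2Cl2, 0 °C; cold aq. NaHCO3 wash; used crude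
Reagents that add atoms: phosphorus tribromide, BrP(Br)Br
Why: Bromination of benzylic alcohols with PBr3 through a bromophosphite and bromide displacement, fast at 0 °C because the trialkoxy-substituted benzylic carbons ionise easily, with the labile bis(bromide) taken on without chromatography and the aryl benzyl ethers and ketone inert at this temperature.

Step 6
Reactants: 10 pent-2-ynoic acid; 11 tert-butyl acetate
Product: 14 tert-butyl 3-oxohept-4-ynoate, via pent-2-ynoyl chloride 12 (not isolated), via lithium enolate of tert-butyl acetate 13 (not isolated)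
Conditions: 10, (COCl)2, cat. DMF, CH2Cl2, 0 °C → rt; 11 (2.2 equiv), LiN(iPr)2 (2.2 equiv), THF, −78 °C; then 12, −78 °C; AcOH quench at −78 °C
Reagents that add atoms: none
Why: Crossed Claisen acylation of a lithium ester enolate by an acid chloride, in which the hard enolate attacks the acyl carbon and not the alkyne terminus at −78 °C, the second equivalent of enolate deprotonates the β-keto ester as it forms and so blocks double acylation, and the cold acidic quench keeps the liberated amine from adding to the ynone.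

Step 7
Reactants: 9 (2R)-1-[2,4,6-tris(benzyloxy)-3,5-bis(bromomethyl)phenyl]-2-methylbutan-1-one; 14 tert-butyl 3-oxohept-4-ynoate
Product: 16 di-tert-butyl 2,2'-{[2,4,6-tris(benzyloxy)-5-[(2R)-2-methylbutanoyl]-1,3-phenylene]bis(methylene)}bis(3-oxohept-4-ynoate) (epimer mixture at both C2 centres), via sodium enolate of keto ester 15 (not isolated)
Conditions: 14 (2.4 equiv), NaH (2.3 equiv), THF, 0 °C; then 9, 0 °C → rt
Reagents that add atoms: none
Why: Acetoacetic-ester-type C-alkylation (SN2) of the chelated sodium enolate by the activated benzylic bromides, where a preformed enolate in THF favours carbon over oxygen, leaves no free base to touch the ketone alpha-carbon, is itself a poor Michael acceptor and gives a product too hindered for a second alkylation; the two new keto ester stereocentres are uncontrolled and need no control because both become sp2 carbons in step 8.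

Step 8
Reactants: 16 di-tert-butyl 2,2'-{[2,4,6-tris(benzyloxy)-5-[(2R)-2-methylbutanoyl]-1,3-phenylene]bis(methylene)}bis(3-oxohept-4-ynoate)
Product: 17 (2R)-1-{2,4,6-tris(benzyloxy)-3,5-bis[(6-ethyl-4-hydroxy-2-oxo-2H-pyran-3-yl)methyl]phenyl}-2-methylbutan-1-one
Conditions: Ph3PAuNTf2 (5 mol% per alkyne), MeNO2/AcOH (4:1), rt
Reagents that add atoms: none
Why: Cationic monovalent gold coordinates each ynone triple bond and the carbonyl oxygen of the neighbouring tert-butyl ester adds anti to the metal at the ethyl-bearing carbon, giving a cyclic oxocarbenium vinylgold species that expels isobutene, is protodeaurated at C5 by acetic acid and tautomerises to the aromatic 4-hydroxy-2-pyrone. The closest known reaction is the gold-catalysed conversion of tert-butyl 3-oxoalk-4-ynoates, alpha-substituted ones included, into 6-substituted 4-hydroxy-2-pyrones, and the silver-free preformed catalyst avoids strong-acid traces that could strip the tert-butyl esters early. Each of the two pyrone rings closes in the 6-endo-dig mode at O1–C6. No stereocentre is created: the two epimeric keto ester carbons become sp2 C3, and the remote (R)-centre is not enolised in this weakly acidic medium. The step needs 6-endo over 5-exo closure and attack by the ester oxygen alone; the polarisation of the ynone places the electrophilic site at C6, and ring A is fully substituted with all three phenols benzylated, so neither an arene carbon nor a free hydroxyl can compete. The two arms react independently, so the twofold closure is the same event run twice.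

Step 9
Reactants: 17 (2R)-1-{2,4,6-tris(benzyloxy)-3,5-bis[(6-ethyl-4-hydroxy-2-oxo-2H-pyran-3-yl)methyl]phenyl}-2-methylbutan-1-one
Product: 18 (2R)-1-{2,4,6-tris(benzyloxy)-3,5-bis[(6-ethyl-4-hydroxy-5-iodo-2-oxo-2H-pyran-3-yl)methyl]phenyl}-2-methylbutan-1-one
Conditions: NIS (2.2 equiv), MeCN, 0 °C → rt, dark
Reagents that add atoms: N-iodosuccinimide, O=C1CCC(=O)N1I
Why: Electrophilic aromatic iodination of the 4-hydroxy-2-pyrone, where C5 is the only ring carbon that can lose a proton because C3 carries the benzylic methylene, any iodine that adds at C3 sits in an α-iodo-1,3-dicarbonyl that hands it back so that substitution should funnel to C5, and ring A has no free position.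

Step 10
Reactants: 18 (2R)-1-{2,4,6-tris(benzyloxy)-3,5-bis[(6-ethyl-4-hydroxy-5-iodo-2-oxo-2H-pyran-3-yl)methyl]phenyl}-2-methylbutan-1-one
Product: 19 (2R)-1-{2,4,6-tris(benzyloxy)-3,5-bis[(6-ethyl-4-hydroxy-5-methyl-2-oxo-2H-pyran-3-yl)methyl]phenyl}-2-methylbutan-1-one
Conditions: MeZnCl (6 equiv), Pd(PPh3)4 (10 mol%), THF, 0 → 60 °C; 1 M HCl work-up
Reagents that add atoms: methylzinc chloride, C[Zn]Cl
Why: Negishi cross-coupling, in which the first two equivalents of MeZnCl turn the acidic pyrone hydroxyls into chlorozinc pyronates (a transient protection, with loss of methane), zerovalent palladium inserts into each C5–I bond as it does in couplings of unprotected iodo-hydroxypyrones, and transmetalation followed by reductive elimination installs both methyl groups under non-basic conditions that spare the benzyl ethers and the (R)-centre.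

Step 11
Reactants: 19 (2R)-1-{2,4,6-tris(benzyloxy)-3,5-bis[(6-ethyl-4-hydroxy-5-methyl-2-oxo-2H-pyran-3-yl)methyl]phenyl}-2-methylbutan-1-one
Product: 20 (2R)-1-{3,5-bis[(6-ethyl-4-hydroxy-5-methyl-2-oxo-2H-pyran-3-yl)methyl]-2,4,6-trihydroxyphenyl}-2-methylbutan-1-one (CNP0174567.1)
Conditions: H2 (1 atm), 10% Pd/C, EtOAc/MeOH, rt; stopped at full debenzylation
Reagents that add atoms: none
Why: Hydrogenolysis of aryl benzyl ethers over Pd/C, in which the three O–CH2Ph bonds are cleaved quickly while the fully substituted pyrones and the hydrogen-bonded aryl ketone are reduced far more slowly, and the neutral medium leaves the (R)-centre untouched.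

**Compound list**

1 | phloroglucinol (benzene-1,3,5-triol) | Oc1cc(O)cc(O)c1 | starting material
2 | 2,4,6-trihydroxy-1,3-phenylenebis(N,N-dimethylmethaniminium) dichloride (formed in the flask) | C[N+](C)=Cc1c(O)cc(O)c(C=[N+](C)C)c1O.[Cl-].[Cl-] | intermediate
3 | 2,4,6-trihydroxybenzene-1,3-dicarbaldehyde | O=Cc1c(O)cc(O)c(C=O)c1O | intermediate
4 | (R)-2-methylbutanoic acid | CC[C@@H](C)C(O)=O | starting material
5 | (R)-2-methylbutanoyl chloride (formed in the flask) | CC[C@@H](C)C(Cl)=O | intermediate
6 | (R)-2,4,6-trihydroxy-5-(2-methylbutanoyl)benzene-1,3-dicarbaldehyde | CC[C@@H](C)C(=O)c1c(O)c(C=O)c(O)c(C=O)c1O | intermediate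
7 | (R)-2,4,6-tris(benzyloxy)-5-(2-methylbutanoyl)benzene-1,3-dicarbaldehyde | CC[C@@H](C)C(=O)c1c(OCc2ccccc2)c(C=O)c(OCc2ccccc2)c(C=O)c1OCc1ccccc1 | intermediate
8 | (2R)-1-[2,4,6-tris(benzyloxy)-3,5-bis(hydroxymethyl)phenyl]-2-methylbutan-1-one | CC[C@@H](C)C(=O)c1c(OCc2ccccc2)c(CO)c(OCc2ccccc2)c(CO)c1OCc1ccccc1 | intermediate
9 | (2R)-1-[2,4,6-tris(benzyloxy)-3,5-bis(bromomethyl)phenyl]-2-methylbutan-1-one | CC[C@@H](C)C(=O)c1c(OCc2ccccc2)c(CBr)c(OCc2ccccc2)c(CBr)c1OCc1ccccc1 | intermediate
10 | pent-2-ynoic acid | CCC#CC(O)=O | starting material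
11 | tert-butyl acetate | CC(=O)OC(C)(C)C | starting material
12 | pent-2-ynoyl chloride (formed in the flask) | CCC#CC(Cl)=O | intermediate
13 | lithium enolate of tert-butyl acetate (formed in the flask) | [Li+].C=C([O-])OC(C)(C)C | intermediate
14 | tert-butyl 3-oxohept-4-ynoate | CCC#CC(=O)CC(=O)OC(C)(C)C | intermediate
15 | sodium enolate of tert-butyl 3-oxohept-4-ynoate (formed in the flask) | [Na+].CCC#CC(=O)/C=C(\[O-])OC(C)(C)C | intermediate
16 | di-tert-butyl 2,2'-{[2,4,6-tris(benzyloxy)-5-[(2R)-2-methylbutanoyl]-1,3-phenylene]bis(methylene)}bis(3-oxohept-4-ynoate), epimer mixture at both C2 centres | CC[C@@H](C)C(=O)c1c(OCc2ccccc2)c(CC(C(=O)OC(C)(C)C)C(=O)C#CCC)c(OCc2ccccc2)c(CC(C(=O)OC(C)(C)C)C(=O)C#CCC)c1OCc1ccccc1 | intermediate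
17 | (2R)-1-{2,4,6-tris(benzyloxy)-3,5-bis[(6-ethyl-4-hydroxy-2-oxo-2H-pyran-3-yl)methyl]phenyl}-2-methylbutan-1-one | CC[C@@H](C)C(=O)c1c(OCc2ccccc2)c(Cc2c(O)cc(CC)oc2=O)c(OCc2ccccc2)c(Cc2c(O)cc(CC)oc2=O)c1OCc1ccccc1 | intermediate
18 | (2R)-1-{2,4,6-tris(benzyloxy)-3,5-bis[(6-ethyl-4-hydroxy-5-iodo-2-oxo-2H-pyran-3-yl)methyl]phenyl}-2-methylbutan-1-one | CC[C@@H](C)C(=O)c1c(OCc2ccccc2)c(Cc2c(O)c(I)c(CC)oc2=O)c(OCc2ccccc2)c(Cc2c(O)c(I)c(CC)oc2=O)c1OCc1ccccc1 | intermediate
19 | (2R)-1-{2,4,6-tris(benzyloxy)-3,5-bis[(6-ethyl-4-hydroxy-5-methyl-2-oxo-2H-pyran-3-yl)methyl]phenyl}-2-methylbutan-1-one | CC[C@@H](C)C(=O)c1c(OCc2ccccc2)c(Cc2c(O)c(C)c(CC)oc2=O)c(OCc2ccccc2)c(Cc2c(O)c(C)c(CC)oc2=O)c1OCc1ccccc1 | intermediate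
20 | (2R)-1-{3,5-bis[(6-ethyl-4-hydroxy-5-methyl-2-oxo-2H-pyran-3-yl)methyl]-2,4,6-trihydroxyphenyl}-2-methylbutan-1-one (CNP0174567.1) | CCc1oc(=O)c(Cc2c(O)c(Cc3c(O)c(C)c(CC)oc3=O)c(O)c(C(=O)[C@H](C)CC)c2O)c(O)c1C | target

Total step count: 11. Longest linear sequence: 10 steps (steps 1–5 and 7–11); step 6 is a one-step side branch.

**Steps most likely to fail**

1. Step 8. The second ring closure may stall through catalyst deactivation, or a tert-butyl group may be lost before closure so that the resulting β-keto acid decarboxylates. The fallback uses no gold and closes the lactone C–O bond by acyl substitution. Starting from 16, pyrrolidine in EtOH at rt should add to both ynones (aza-Michael addition) to give the bis(enaminone) F1. Oxalic acid in THF/H2O at rt should hydrolyse both enaminones to the bis(3,5-dioxoheptanoate) F2. TFA/TFAA in CH2Cl2 at 0 °C should then cleave the tert-butyl esters and cyclodehydrate each 3,5-dioxo acid to the 4-hydroxy-2-pyrone, rejoining the route at 17.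

2. Step 7. The electron-rich benzylic bromide may ionise and decompose, the enolate may be alkylated on oxygen, or the enolate may add in Michael fashion to the ynone of the product and form oligomers. The fallback brings in the ynone only after the C–C bond is made. Starting from 9, the sodium enolate of allyl tert-butyl malonate (NaH, THF, 0 °C) should give the bis(allyl tert-butyl malonate) F3. Pd(PPh3)4 with morpholine in THF at rt should remove both allyl esters to give the bis(malonic acid mono-tert-butyl ester) F4. MgCl2/Et3N in MeCN followed by pent-2-ynoyl chloride 12 should acylate each magnesium enolate (decarboxylative Claisen acylation), and decarboxylation on acidic work-up returns to the route at 16.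

3. Step 10. Oxidative addition into the electron-rich zinc pyronate may be slow, and protodeiodination may return 17. The fallback caps the pyrone hydroxyls first. Starting from 18, Mitsunobu etherification (BnOH, PPh3, DIAD, THF, 0 °C → rt) should give the penta-O-benzyl bis(5-iodopyrone) F5. Negishi coupling (MeZnCl, Pd(PPh3)4, THF, 60 °C) on this ordinary heteroaryl iodide should give the penta-O-benzyl bis(5-methylpyrone) F6. Hydrogenolysis under the conditions of step 11 then removes all five benzyl groups and arrives at 20.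

Further compounds
F1 | step 8 | di-tert-butyl 2,2'-{[2,4,6-tris(benzyloxy)-5-[(2R)-2-methylbutanoyl]-1,3-phenylene]bis(methylene)}bis[(4E)-3-oxo-5-(pyrrolidin-1-yl)hept-4-enoate], epimer mixture at both C2 centres | CC[C@@H](C)C(=O)c1c(OCc2ccccc2)c(CC(C(=O)OC(C)(C)C)C(=O)/C=C(/N2CCCC2)CC)c(OCc2ccccc2)c(CC(C(=O)OC(C)(C)C)C(=O)/C=C(/N2CCCC2)CC)c1OCc1ccccc1
F2 | step 8 | di-tert-butyl 2,2'-{[2,4,6-tris(benzyloxy)-5-[(2R)-2-methylbutanoyl]-1,3-phenylene]bis(methylene)}bis(3,5-dioxoheptanoate), epimer mixture at both C2 centres | CC[C@@H](C)C(=O)c1c(OCc2ccccc2)c(CC(C(=O)OC(C)(C)C)C(=O)CC(=O)CC)c(OCc2ccccc2)c(CC(C(=O)OC(C)(C)C)C(=O)CC(=O)CC)c1OCc1ccccc1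
F3 | step 7 | diallyl di-tert-butyl 2,2'-{[2,4,6-tris(benzyloxy)-5-[(2R)-2-methylbutanoyl]-1,3-phenylene]bis(methylene)}dimalonate (one allyl and one tert-butyl ester on each malonate), epimer mixture | CC[C@@H](C)C(=O)c1c(OCc2ccccc2)c(CC(C(=O)OCC=C)C(=O)OC(C)(C)C)c(OCc2ccccc2)c(CC(C(=O)OCC=C)C(=O)OC(C)(C)C)c1OCc1ccccc1
F4 | step 7 | 2,2'-{[2,4,6-tris(benzyloxy)-5-[(2R)-2-methylbutanoyl]-1,3-phenylene]bis(methylene)}bis[3-(tert-butoxy)-3-oxopropanoic acid], epimer mixture | CC[C@@H](C)C(=O)c1c(OCc2ccccc2)c(CC(C(O)=O)C(=O)OC(C)(C)C)c(OCc2ccccc2)c(CC(C(O)=O)C(=O)OC(C)(C)C)c1OCc1ccccc1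
F5 | step 10 | (2R)-1-{2,4,6-tris(benzyloxy)-3,5-bis[(4-benzyloxy-6-ethyl-5-iodo-2-oxo-2H-pyran-3-yl)methyl]phenyl}-2-methylbutan-1-one | CC[C@@H](C)C(=O)c1c(OCc2ccccc2)c(Cc2c(OCc3ccccc3)c(I)c(CC)oc2=O)c(OCc2ccccc2)c(Cc2c(OCc3ccccc3)c(I)c(CC)oc2=O)c1OCc1ccccc1
F6 | step 10 | (2R)-1-{2,4,6-tris(benzyloxy)-3,5-bis[(4-benzyloxy-6-ethyl-5-methyl-2-oxo-2H-pyran-3-yl)methyl]phenyl}-2-methylbutan-1-one | CC[C@@H](C)C(=O)c1c(OCc2ccccc2)c(Cc2c(OCc3ccccc3)c(C)c(CC)oc2=O)c(OCc2ccccc2)c(Cc2c(OCc3ccccc3)c(C)c(CC)oc2=O)c1OCc1ccccc1
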